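I count target and solid product in molar units rather than in percent of the solid substrate charged.

| setting | green | teal | flask |
|---|---|---|---|
| solid substrate | 0.040 M | 0.088 M | 0.059 M |
| solid reagent | 0.118 M | 0.118 M | 0.118 M |
| remark | run made earlier | run made earlier |  |
| time |  |  | 25 h |

- green (time / h: target / %, solid product / %): 3.00: 0.8, 0.6; 8.00: 1.6, 0.3; 15.0: 7.0, 0; 25.0: 11.1, 0.3
- teal (time / h: target / %, solid product / %): 6.00: 0.6, 0; 12.0: 2.4, 0.4; 20.0: 4.7, 0; 25.0: 4.8, 0.2

(readings scatter by 0.5 percentage points)

- target is meant together with its solid product
- solid, in amounts per volume of the solution: solid substrate, solid product, solid reagent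
- at the start none of the solid substrate is in solution
- at the start none of the solid reagent is in solution
- dissolved substrate means what is dissolved; the solid is not counted in it

- how much target and solid product together there is at 25 h, in percent of the solid substrate charged
- concentration of dissolved substrate in solution at 25 h, in percent of saturation

At 25 h, target and solid product together stand at 4.56 mM in the green run and 4.40 mM in the teal run, although teal holds 2.20 times the solid substrate. That gap is smaller than the scatter of one teal reading, 0.440 mM. So I take their mean, 4.48 mM, and call it the molar make: the concentration of target and solid product together at 25 h, with 0.118 M of solid reagent charged.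

For the new flask, with 0.059 M of solid substrate, dividing gives 7.59%. The readings hold no measure of dissolved substrate, so I give no figure for saturation.

The forecast says 7.6% and 99% of saturation, with the thought that “the solid simply keeps the solution saturated”.

The flask gives 6.97% of target and solid product, and dissolved substrate at 52.9% of saturation.

    solid substrate ⇌ dissolved substrate, rate k1*(cs1 - [dissolved substrate]) while solid is left; crystals form when [dissolved substrate] > cs1 (solubility = 32.0 mM, k = 8.67 × 10⁻⁴ min⁻¹)
    dissolved substrate + coupling partner → target (k = 0.0168 M⁻¹ min⁻¹)
    dissolved substrate + target → side product (k = 0.0530 M⁻¹ min⁻¹)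
    solid product ⇌ target, rate k4*(cs4 - [target]) while solid is left; crystals form when [target] > cs4 (solubility = 21.0 mM, k = 0.0125 min⁻¹)
    solid reagent ⇌ coupling partner, rate k5*(cs5 - [coupling partner]) while solid is left; crystals form when [coupling partner] > cs5 (solubility = 39.0 mM, k = 0.00734 min⁻¹)
    target ⇌ isomer of the product (K = 2.20, k = 3.28 × 10⁻⁴ min⁻¹)
    2 coupling partner → self-condensation product (k = 0.0477 M⁻¹ min⁻¹)

At 25.0 h this flask still holds 54.6% of its charge as solid substrate, beside 28.7% as dissolved substrate. Its own molar make is 4.11 mM, against the 4.48 mM read from the two runs. For the same recipe with 0.024 M of solid substrate, the carried make gives 18.7%, and that flask stands at 17.0%.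

(The runs were generated by integration from invented constants, noise included.)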